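D was the product I was after, and it ended at 51.6 % in delta, 51.1 % in gamma and 51.7 % in beta.

| flask | G | E | temperature | remark | time |
|---|---|---|---|---|---|
| delta | 10 mM | 2 equiv | 20 °C | run made earlier |  |
| gamma | 40 mM | 2 equiv | 32 °C | run made earlier |  |
| beta | 20 mM | 4 equiv | 20 °C | run made earlier |  |
| Saturday's | 20 mM | 2.00 equiv | 40 °C |  | 15 h |
| Tuesday's | 20 mM | 2.00 equiv | 25 °C |  | 15 h |

| run | time / h | L / % | D / % | G / % | Z / % | X / % |
|---|---|---|---|---|---|---|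
| delta | 3.00 | 1.8 | 43.6 | 0.2 | 12.2 | 18.5 |
| delta | 6.00 | 0.1 | 51.2 | 0 | 2.0 | 18.7 |
| delta | 10.0 | 0.3 | 51.8 | 0.4 | 0 | 18.7 |
| delta | 12.0 | 0.7 | 51.4 | 0 | 0 | 19.5 |
| delta | 15.0 | 0 | 51.8 | 0 | 0 | 19.5 |
| delta | 20.0 | 0.1 | 51.6 | 0 | 0 | 19.3 |
| gamma | 1.33 | 0 | 49.7 | 0.1 | 1.2 | 24.0 |
| gamma | 2.50 | 0.4 | 50.5 | 0.1 | 0 | 23.7 |
| gamma | 4.00 | 0.2 | 51.0 | 0 | 0.4 | 23.4 |
| gamma | 6.00 | 0.1 | 51.3 | 0 | 0 | 22.9 |
| gamma | 10.0 | 0 | 50.7 | 0 | 0 | 23.4 |
| gamma | 20.0 | 0 | 51.1 | 0.3 | 0 | 24.1 |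
| beta | 4.00 | 3.7 | 45.4 | 0.3 | 7.0 | 17.8 |
| beta | 8.00 | 0.9 | 51.7 | 0 | 0.8 | 18.4 |
| beta | 10.0 | 0.2 | 52.3 | 0.4 | 0.5 | 19.1 |
| beta | 15.0 | 0 | 51.8 | 0.2 | 0 | 19.1 |
| beta | 20.0 | 0 | 51.7 | 0 | 0.5 | 19.1 |

(each reading ± 0.3 percentage points)

* which of these there is most of at the end, counted by the G in it, Saturday's (D / Z / G / X / L)
* which of these there is most of at the end, counted by the G in it, Tuesday's (D / Z / G / X / L)
* amount of the one of these that there is most of at the end, in percent of the G charged, Saturday's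
* amount of the one of these that there is most of at the end, in percent of the G charged, Tuesday's

- reactions considered so far: G + E <-> L; G -> X; G -> Z; Z -> D; 2 E -> Q; Z -> J

The odd thing was this: from delta (10 mM, 20 °C) to gamma (40 mM, 32 °C), the last reading of X rose by 4.8 percentage points, yet that of D read 0.5 points lower. From delta to beta, cG went from 10 mM to 20 mM and E from 2 equiv to 4 equiv, with X reading 19.1 % against 19.3 % and D as above, so I took temperature as the setting to reckon with. I read each end as two forks: G goes to X or Z, then Z goes to D or J, with unread J as the remainder. For each fork I took the odds (a selectivity factor): X over what is not X, and D over J.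

X odds: delta 0.239, gamma 0.318

D odds: delta 1.77, gamma 2.06

The multiple on a fork's odds for that temperature step I called its fork factor: 1.33 for X, 1.16 for D. That cleared the puzzle: by these readings gamma sent less G down the Z path than delta, 75.9 % against 80.7 %, but D took a larger share of it than in delta, 67.3 % against 63.9 %.

I assumed each factor held per equal temperature step:

Saturday's: 1.67 steps, X 0.384 in odds, D 50.2 %

Tuesday's: 0.417 steps, D 51.5 %

The time, 15 h, was longer than the 10.0 h at which delta's D read 51.8 %, against 51.6 % at its last reading. The forecast named D for Saturday's at 50.4 % and D for Tuesday's at 51.4 %, close to my figures but not the same: “The two effects nearly cancel, leaving D almost flat.”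

Saturday's flask gave D at 49.9 %, and Tuesday's gave D at 51.6 %.

    G + E ⇌ L (K = 16.0 M⁻¹, k = 0.270 M⁻¹ min⁻¹, Ea = 47.0 kJ mol⁻¹, ΔH = −90.0 kJ mol⁻¹)
    G → X (k = 0.0290 min⁻¹, Ea = 96.0 kJ mol⁻¹)
    G → Z (k = 0.110 min⁻¹, Ea = 79.0 kJ mol⁻¹)
    Z → D (k = 0.0150 min⁻¹, Ea = 101 kJ mol⁻¹)
    2 E → Q (k = 0.210 M⁻¹ min⁻¹, Ea = 69.0 kJ mol⁻¹)
    Z → J (k = 0.00800 min⁻¹, Ea = 94.0 kJ mol⁻¹)
    (constants at 25 °C)

I put the same fork factors on Saturday's flask moved to 65 °C, all amounts and the time held. That is 3.75 steps, so X odds of 0.692 and D odds of 3.11. They gave X 40.9 % and D 44.7 %. The neighbour flask ended with X at 37.2 % and D at 45.4 %, still ahead of X by 8.2 points.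

(The runs were generated by integration for an exercise; scatter was added.)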